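**Retrosynthetic overview**
1. Target 26 ⇐ O-acetylation of macrocyclic alcohol 25.
2. 25 ⇐ the ten-membered ring is closed last through the C7–C8 bond: the allylchromium from a 3-(bromomethyl)butenolide makes C7 (β-carbon of the lactone carbonyl, a homoenolate-type carbanion equivalent) attack the C8 aldehyde, which also creates the α-methylene lactone and sets C7 and C8.
3. Bromobutenolide (five-membered ring, formed first) ⇐ ring-closing metathesis of a 2-(bromomethyl)acrylate of a bis-allylic alcohol; C6 comes from an enantioselective alkynylation of acrolein.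
4. The C4=C5 geometry and C15 ⇐ hydroxyl-directed trans-hydroalumination/iodination of the alkyne, then Stille hydroxymethylation.
5. C2 ketone and C8 aldehyde ⇐ two 1,3-dithiane acyl-anion equivalents, joined to 3-chloro-2-(chloromethyl)prop-1-ene and a propargyl bromide (C1–C2, C2–C3, C8–C9).

Assumption: germacrane numbering is used for locants, C10(=C14H2)–C1H2–C2(=O)–C3H2–C4(C15H2OAc)=C5H–C6H(O)–C7H–C8H(OAc)–C9H2 with lactone C11(=C13H2)–C12; the target is (6R,7R,8S) with C3 and C6 trans across C4=C5.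

**Route**

Step 1
Reactants: 1 1,3-dithiane; 2 3-chloro-2-(chloromethyl)prop-1-ene
Product: 4 2,2'-(2-methylidenepropane-1,3-diyl)bis(1,3-dithiane), via 2-lithio-1,3-dithiane 3 (not isolated)
Conditions: 1 (2.1 equiv), n-BuLi (2.1 equiv), THF, −30 °C, 2 h; then 2 (1.0 equiv), −78 °C to rt
Reagents that add atoms: 3-chloro-2-(chloromethyl)prop-1-ene (2), C=C(CCl)CCl
Why: Corey–Seebach alkylation; the formyl-anion equivalent displaces both allylic chlorides (SN2 and SN2' give the same product), forming C1–C2 and C8–C9 with no stereocentre.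

Step 2
Reactants: 4 2,2'-(2-methylidenepropane-1,3-diyl)bis(1,3-dithiane); 5 3-bromo-1-(trimethylsilyl)prop-1-yne
Product: 8 2-{2-[(1,3-dithian-2-yl)methyl]prop-2-en-1-yl}-2-(prop-2-yn-1-yl)-1,3-dithiane, via monolithiated bis(dithiane) 6 (not isolated), via C-silylated alkyne 7 (not isolated)
Conditions: n-BuLi (1.0 equiv), THF, −30 °C, 2 h; 5 (1.0 equiv), −78 to 0 °C; then MeOH, K2CO3 (cat.), rt, same pot
Reagents that add atoms: 3-bromo-1-(trimethylsilyl)prop-1-yne (5), C[Si](C)(C)C#CCBr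
Why: Corey–Seebach alkylation of the mono-anion of the symmetric bis(dithiane) (statistical, unreacted 4 is recycled) forms C2–C3; the silyl cap prevents acetylide and allene side reactions and is removed by methanolysis; no stereocentre.

Step 3
Reactants: 8 2-{2-[(1,3-dithian-2-yl)methyl]prop-2-en-1-yl}-2-(prop-2-yn-1-yl)-1,3-dithiane; 9 acrolein
Product: 12 (3S)-6-(2-{2-[(1,3-dithian-2-yl)methyl]prop-2-en-1-yl}-1,3-dithian-2-yl)hex-1-en-4-yn-3-ol, via alkynyl(methyl)zinc 10 (not isolated), via methylzinc alkoxide 11 (not isolated)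
Conditions: Me2Zn (3 equiv), (R,R)-ProPhenol (20 mol %), Ph3P=O (40 mol %), toluene, 0 °C; 9 (3 equiv, slow addition), 4 °C, 36 h; aqueous quench
Reagents that add atoms: acrolein (9), C=CC=O
Why: catalytic enantioselective zinc alkynylide addition to an aldehyde sets C6 by delivery of the alkynyl group to the Re face of acrolein, giving the (S)-carbinol (the antipodal ligand is used if the sense of induction proves opposite).

Step 4
Reactants: 12 (3S)-6-(2-{2-[(1,3-dithian-2-yl)methyl]prop-2-en-1-yl}-1,3-dithian-2-yl)hex-1-en-4-yn-3-ol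
Product: 14 (3S,4Z)-6-(2-{2-[(1,3-dithian-2-yl)methyl]prop-2-en-1-yl}-1,3-dithian-2-yl)-5-iodohexa-1,4-dien-3-ol, via cyclic vinylalanate 13 (not isolated)
Conditions: NaAlH2(OCH2CH2OMe)2 (1.6 equiv), THF, 0 °C to rt; then I2, THF, −78 °C; aqueous Na2S2O3 work-up
Reagents that add atoms: iodine, II
Why: hydroxyl-directed trans-hydroalumination of the propargylic alcohol (hydride to C5, aluminium to C4 in a five-membered alanate) followed by iodinolysis with retention places iodine on C4 cis to C6 and so fixes the C4=C5 geometry.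

Step 5
Reactants: 14 (3S,4Z)-6-(2-{2-[(1,3-dithian-2-yl)methyl]prop-2-en-1-yl}-1,3-dithian-2-yl)-5-iodohexa-1,4-dien-3-ol; 15 (tributylstannyl)methanol
Product: 16 (2Z,4S)-2-[(2-{2-[(1,3-dithian-2-yl)methyl]prop-2-en-1-yl}-1,3-dithian-2-yl)methyl]hexa-2,5-diene-1,4-diol
Conditions: Pd(PPh3)4 (10 mol %), dioxane, 90 °C
Reagents that add atoms: (tributylstannyl)methanol (15), CCCC[Sn](CCCC)(CCCC)CO
Why: Stille cross-coupling transfers the hydroxymethyl group (C15) with retention of alkene geometry, so C15 is cis and C3 trans to C6.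

Step 6
Reactants: 16 (2Z,4S)-2-[(2-{2-[(1,3-dithian-2-yl)methyl]prop-2-en-1-yl}-1,3-dithian-2-yl)methyl]hexa-2,5-diene-1,4-diol
Product: 17 (2Z,4S)-4-hydroxy-2-[(2-{2-[(1,3-dithian-2-yl)methyl]prop-2-en-1-yl}-1,3-dithian-2-yl)methyl]hexa-2,5-dien-1-yl acetate
Conditions: AcCl (1.05 equiv), 2,4,6-collidine (2 equiv), CH2Cl2, −78 °C
Reagents that add atoms: acetyl chloride, CC(Cl)=O
Why: kinetically selective O-acylation of the primary allylic alcohol over the hindered secondary one at low temperature with a hindered base.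

Step 7
Reactants: 17 (2Z,4S)-4-hydroxy-2-[(2-{2-[(1,3-dithian-2-yl)methyl]prop-2-en-1-yl}-1,3-dithian-2-yl)methyl]hexa-2,5-dien-1-yl acetate; 18 2-(bromomethyl)prop-2-enoic acid
Product: 20 (2Z,4S)-4-{[2-(bromomethyl)prop-2-enoyl]oxy}-2-[(2-{2-[(1,3-dithian-2-yl)methyl]prop-2-en-1-yl}-1,3-dithian-2-yl)methyl]hexa-2,5-dien-1-yl acetate, via O-acylisourea 19 (not isolated)
Conditions: N,N'-diisopropylcarbodiimide (1.2 equiv), DMAP (5 mol %), CH2Cl2, −20 to 0 °C
Reagents that add atoms: 2-(bromomethyl)prop-2-enoic acid (18), C=C(CBr)C(O)=O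
Why: Steglich esterification acylates the C6 hydroxyl with retention; low temperature and only catalytic DMAP limit attack on the allylic bromide.

Step 8
Reactants: 20 (2Z,4S)-4-{[2-(bromomethyl)prop-2-enoyl]oxy}-2-[(2-{2-[(1,3-dithian-2-yl)methyl]prop-2-en-1-yl}-1,3-dithian-2-yl)methyl]hexa-2,5-dien-1-yl acetate
Product: 21 (2Z)-3-[(2R)-4-(bromomethyl)-5-oxo-2,5-dihydrofuran-2-yl]-2-[(2-{2-[(1,3-dithian-2-yl)methyl]prop-2-en-1-yl}-1,3-dithian-2-yl)methyl]prop-2-en-1-yl acetate
Conditions: second-generation Hoveyda–Grubbs catalyst (15 mol %), toluene (5 mM), 80 °C, argon sparge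
Reagents that add atoms: none
Why: ring-closing metathesis of the vinyl group with the acrylate gives the butenolide; the trisubstituted and 1,1-disubstituted alkenes cannot close an unstrained ring, and C6 is untouched (its descriptor becomes R only through a priority change).

Step 9
Reactants: 21 (2Z)-3-[(2R)-4-(bromomethyl)-5-oxo-2,5-dihydrofuran-2-yl]-2-[(2-{2-[(1,3-dithian-2-yl)methyl]prop-2-en-1-yl}-1,3-dithian-2-yl)methyl]prop-2-en-1-yl acetate
Product: 22 (2Z)-3-[(2R)-4-(bromomethyl)-5-oxo-2,5-dihydrofuran-2-yl]-2-(4-methylidene-2,6-dioxohexyl)prop-2-en-1-yl acetate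
Conditions: PhI(OCOCF3)2 (2.5 equiv), MeCN/H2O 9:1, 0 °C, 10 min; rapid extractive work-up, used crude
Reagents that add atoms: water, O
Why: oxidative dithioacetal hydrolysis with a hypervalent iodine reagent unmasks the C2 ketone and C8 aldehyde without base, which would conjugate the skipped enone and enal or racemise the butenolide C6.

Step 10
Reactants: 22 (2Z)-3-[(2R)-4-(bromomethyl)-5-oxo-2,5-dihydrofuran-2-yl]-2-(4-methylidene-2,6-dioxohexyl)prop-2-en-1-yl acetate
Product: 25 (6R,7R,8S)-15-acetoxy-8-hydroxy-2-oxogermacra-4,10(14),11(13)-trien-12,6-olide, via allylchromium dichloride 23 (not isolated), via chromium alkoxide 24 (not isolated)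
Conditions: CrCl2 (8 equiv), degassed THF, 25 °C, syringe-pump addition of 22 over 10 h (final 2 mM); aqueous work-up
Reagents that add atoms: none
Why: intramolecular Nozaki–Hiyama-type Barbier allylation in which the bromobutenolide becomes an allylchromium that attacks the aldehyde through C7 and closes the ten-membered ring; the ketone is spared because allylchromium is aldehyde-selective and the trans C4=C5 alkene forbids a six-membered closure onto C2; a Zimmerman–Traxler chair with the ring-locked E-allyl unit and C9 equatorial should give the 7R,8S (anti) relationship, and attack on the C7 face opposite C5 gives the trans-fused lactone.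

Step 11
Reactants: 25 (6R,7R,8S)-15-acetoxy-8-hydroxy-2-oxogermacra-4,10(14),11(13)-trien-12,6-olide
Product: 26 (6R,7R,8S)-8,15-diacetoxy-2-oxogermacra-4,10(14),11(13)-trien-12,6-olide (CNP0183179.1)
Conditions: Ac2O (3 equiv), pyridine, CH2Cl2, 0 °C to rt
Reagents that add atoms: acetic anhydride, CC(=O)OC(C)=O
Why: O-acetylation of the secondary alcohol with retention; DMAP and strong base are avoided so the doubly β,γ-unsaturated ketone and the α-methylene lactone survive.

**Compound list**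
1 | 1,3-dithiane | C1CSCSC1 | starting material
2 | 3-chloro-2-(chloromethyl)prop-1-ene | C=C(CCl)CCl | starting material
3 | 2-lithio-1,3-dithiane | [Li]C1SCCCS1 | intermediate
4 | 2,2'-(2-methylidenepropane-1,3-diyl)bis(1,3-dithiane) | C=C(CC1SCCCS1)CC1SCCCS1 | intermediate
5 | 3-bromo-1-(trimethylsilyl)prop-1-yne | C[Si](C)(C)C#CCBr | starting material
6 | monolithiated bis(dithiane) (2-lithio derivative of 4) | [Li]C1(CC(=C)CC2SCCCS2)SCCCS1 | intermediate
7 | C-silylated alkyne (trimethylsilyl derivative of 8) | C[Si](C)(C)C#CCC1(CC(=C)CC2SCCCS2)SCCCS1 | intermediate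
8 | 2-{2-[(1,3-dithian-2-yl)methyl]prop-2-en-1-yl}-2-(prop-2-yn-1-yl)-1,3-dithiane | C#CCC1(CC(=C)CC2SCCCS2)SCCCS1 | intermediate
9 | acrolein (prop-2-enal) | C=CC=O | starting material
10 | alkynyl(methyl)zinc derived from 8 | C[Zn]C#CCC1(CC(=C)CC2SCCCS2)SCCCS1 | intermediate
11 | methylzinc alkoxide of 12 | C[Zn]O[C@@H](C=C)C#CCC1(CC(=C)CC2SCCCS2)SCCCS1 | intermediate
12 | (3S)-6-(2-{2-[(1,3-dithian-2-yl)methyl]prop-2-en-1-yl}-1,3-dithian-2-yl)hex-1-en-4-yn-3-ol | C=C[C@H](O)C#CCC1(CC(=C)CC2SCCCS2)SCCCS1 | intermediate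
13 | cyclic sodium vinylalanate (1,2-oxaluminole from 12) | [Na+].C=C[C@@H]1O[Al-](OCCOC)(OCCOC)C(CC2(CC(=C)CC3SCCCS3)SCCCS2)=C1 | intermediate
14 | (3S,4Z)-6-(2-{2-[(1,3-dithian-2-yl)methyl]prop-2-en-1-yl}-1,3-dithian-2-yl)-5-iodohexa-1,4-dien-3-ol | C=C[C@H](O)/C=C(\I)CC1(CC(=C)CC2SCCCS2)SCCCS1 | intermediate
15 | (tributylstannyl)methanol | CCCC[Sn](CCCC)(CCCC)CO | starting material
16 | (2Z,4S)-2-[(2-{2-[(1,3-dithian-2-yl)methyl]prop-2-en-1-yl}-1,3-dithian-2-yl)methyl]hexa-2,5-diene-1,4-diol | C=C[C@H](O)/C=C(\CO)CC1(CC(=C)CC2SCCCS2)SCCCS1 | intermediate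
17 | (2Z,4S)-4-hydroxy-2-[(2-{2-[(1,3-dithian-2-yl)methyl]prop-2-en-1-yl}-1,3-dithian-2-yl)methyl]hexa-2,5-dien-1-yl acetate | C=C[C@H](O)/C=C(\COC(C)=O)CC1(CC(=C)CC2SCCCS2)SCCCS1 | intermediate
18 | 2-(bromomethyl)prop-2-enoic acid | C=C(CBr)C(O)=O | starting material
19 | O-acylisourea of 18 with N,N'-diisopropylcarbodiimide | C=C(CBr)C(=O)OC(=NC(C)C)NC(C)C | intermediate
20 | (2Z,4S)-4-{[2-(bromomethyl)prop-2-enoyl]oxy}-2-[(2-{2-[(1,3-dithian-2-yl)methyl]prop-2-en-1-yl}-1,3-dithian-2-yl)methyl]hexa-2,5-dien-1-yl acetate | C=C[C@H](OC(=O)C(=C)CBr)/C=C(\COC(C)=O)CC1(CC(=C)CC2SCCCS2)SCCCS1 | intermediate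
21 | (2Z)-3-[(2R)-4-(bromomethyl)-5-oxo-2,5-dihydrofuran-2-yl]-2-[(2-{2-[(1,3-dithian-2-yl)methyl]prop-2-en-1-yl}-1,3-dithian-2-yl)methyl]prop-2-en-1-yl acetate | BrCC1=C[C@H](OC1=O)/C=C(\COC(C)=O)CC2(CC(=C)CC3SCCCS3)SCCCS2 | intermediate
22 | (2Z)-3-[(2R)-4-(bromomethyl)-5-oxo-2,5-dihydrofuran-2-yl]-2-(4-methylidene-2,6-dioxohexyl)prop-2-en-1-yl acetate | BrCC1=C[C@H](OC1=O)/C=C(\COC(C)=O)CC(=O)CC(=C)CC=O | intermediate
23 | allylchromium dichloride from 22 (trivalent chromium on C13) | Cl[Cr](Cl)CC1=C[C@H](OC1=O)/C=C(\COC(C)=O)CC(=O)CC(=C)CC=O | intermediate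
24 | chromium alkoxide of 25 (O8–CrCl2) | C=C1CC(=O)C/C(COC(C)=O)=C/[C@H]2OC(=O)C(=C)[C@@H]2[C@@H](O[Cr](Cl)Cl)C1 | intermediate
25 | (6R,7R,8S)-15-acetoxy-8-hydroxy-2-oxogermacra-4,10(14),11(13)-trien-12,6-olide | C=C1CC(=O)C/C(COC(C)=O)=C/[C@H]2OC(=O)C(=C)[C@@H]2[C@@H](O)C1 | intermediate
26 | (6R,7R,8S)-8,15-diacetoxy-2-oxogermacra-4,10(14),11(13)-trien-12,6-olide (CNP0183179.1) | C=C1CC(=O)C/C(COC(C)=O)=C/[C@H]2OC(=O)C(=C)[C@@H]2[C@@H](OC(C)=O)C1 | target

**Totals**
Total step count: 11. Longest linear sequence: 11 steps (from 1 and 2).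

**Three steps most likely to fail, each with a fallback**

Step 10 (ring closure and C7/C8 control). The ten-membered closure may favour the other chair and give the C8 epimer. Fallback from 22 to 26: if the chromium-mediated closure gives mainly (6R,7R,8R)-15-acetoxy-8-hydroxy-2-oxogermacra-4,10(14),11(13)-trien-12,6-olide F1, it is esterified under Mitsunobu conditions (AcOH, PPh3, DIAD, toluene, 0 °C). This inverts C8 and gives 26 directly, so C8 is set by invertive C–O substitution instead of by the C–C bond-forming transition state, and step 11 is skipped. A cis-fused lactone (wrong C7) would not be rescued by this.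

Step 8 (metathesis beside four thioether sulfurs and an allylic bromide). Fallback from 20 to 22: the sulfur is removed before metathesis. Compound 20 is treated with PhI(OCOCF3)2 in dry methanol to exchange both dithianes for dimethyl acetals, giving the bis(dimethyl acetal) ester F2. Ring-closing metathesis of this sulfur-free diene (same catalyst, toluene, 60 °C) gives the bromobutenolide bis(dimethyl acetal) F3. Brief hydrolysis (LiBF4, wet MeCN) then gives 22, so steps 8 and 9 are both replaced.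

Step 3 (enantioselective alkynylation of polymerisation-prone acrolein with a sulfur-rich alkyne). Fallback from 8 to 12: the alkyne is deprotonated with EtMgBr (THF, 0 °C) and added to acrolein to give the racemic enynol rac-6-(2-{2-[(1,3-dithian-2-yl)methyl]prop-2-en-1-yl}-1,3-dithian-2-yl)hex-1-en-4-yn-3-ol F4. Kinetic resolution with immobilised Candida antarctica lipase B and vinyl acetate acylates the (R)-enantiomer to the (3R)-acetate F5 and leaves (S)-alcohol 12, which is separated by chromatography.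

**Further compounds**
F1 | step 10 | (6R,7R,8R)-15-acetoxy-8-hydroxy-2-oxogermacra-4,10(14),11(13)-trien-12,6-olide (C8 epimer of 25) | C=C1CC(=O)C/C(COC(C)=O)=C/[C@H]2OC(=O)C(=C)[C@@H]2[C@H](O)C1
F2 | step 8 | (2Z,4S)-4-{[2-(bromomethyl)prop-2-enoyl]oxy}-2-(2,2,6,6-tetramethoxy-4-methylidenehexyl)hexa-2,5-dien-1-yl acetate | C=C[C@H](OC(=O)C(=C)CBr)/C=C(\COC(C)=O)CC(OC)(OC)CC(=C)CC(OC)OC
F3 | step 8 | (2Z)-3-[(2R)-4-(bromomethyl)-5-oxo-2,5-dihydrofuran-2-yl]-2-(2,2,6,6-tetramethoxy-4-methylidenehexyl)prop-2-en-1-yl acetate | BrCC1=C[C@H](OC1=O)/C=C(\COC(C)=O)CC(OC)(OC)CC(=C)CC(OC)OC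
F4 | step 3 | rac-6-(2-{2-[(1,3-dithian-2-yl)methyl]prop-2-en-1-yl}-1,3-dithian-2-yl)hex-1-en-4-yn-3-ol | C=CC(O)C#CCC1(CC(=C)CC2SCCCS2)SCCCS1
F5 | step 3 | (3R)-6-(2-{2-[(1,3-dithian-2-yl)methyl]prop-2-en-1-yl}-1,3-dithian-2-yl)hex-1-en-4-yn-3-yl acetate | C=C[C@@H](OC(C)=O)C#CCC1(CC(=C)CC2SCCCS2)SCCCS1
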